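## Retrosynthetic overview

- C9=C10 is cut last: E-selective cross-metathesis joins a vinyl-carbinol hydroxy-lactone (left half) to a furyl skipped diene (right half).
- The γ-lactone is closed as in the presumed biosynthesis: the Δ4 olefin of an unprotected hydroxy dienoic acid is epoxidised and its own carboxyl opens the epoxide 5-exo at the tertiary carbon with inversion. This is done in one flask without protecting groups, although the free C8 hydroxyl could compete, and it sets C4 and C5 together.
- The acid comes from (S)-linalool (C8 from the chiral pool) by E-selective allylic oxidation, bromination and two-carbon extension with the dianion of acetic acid.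
- The right half comes from pent-1-en-4-yne (methylalumination/iodination fixes the E trisubstituted olefin) and furan-3-carbaldehyde (methylenation, hydroboration, B-alkyl Suzuki coupling).
- Ring order: the furan is bought intact; the lactone is the only ring formed (step 4).

Assumption: (S)-(+)-linalool 1 is purchased as the single enantiomer (ee checked by chiral GC before use); locants C1–C15 refer to the target chain with C1 the lactone carbonyl.

## Route

Step 1
Reactants: 1 (S)-(+)-linalool
Product: 2 (2E,6S)-2,6-dimethylocta-2,7-diene-1,6-diol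
Conditions: SeO2 (0.3 equiv), tBuOOH (3 equiv), salicylic acid (0.1 equiv), CH2Cl2, 0 °C → rt
Reagents that add atoms: tert-butyl hydroperoxide, CC(C)(C)OO (its oxygen is relayed to carbon by the SeO2 catalyst, O=[Se]=O)
Why: Catalytic SeO2 allylic oxidation (ene reaction then [2,3]-sigmatropic shift) hydroxylates only the E-methyl group of the trisubstituted olefin, the vinyl group has no allylic hydrogen, and the C8 stereocentre is not touched.

Step 2
Reactants: 2 (2E,6S)-2,6-dimethylocta-2,7-diene-1,6-diol
Product: 3 (3S,6E)-8-bromo-3,7-dimethylocta-1,6-dien-3-ol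
Conditions: CBr4 (1.1 equiv), PPh3 (1.15 equiv), CH2Cl2, −20 → 0 °C
Reagents that add atoms: carbon tetrabromide, BrC(Br)(Br)Br
Why: Appel bromination proceeds by SN2 at the primary allylic CH2 far faster than at the hindered tertiary alcohol, so the olefin geometry and the stereocentre are kept.

Step 3
Reactants: 3 (3S,6E)-8-bromo-3,7-dimethylocta-1,6-dien-3-ol; 4 acetic acid
Product: 5 (4E,8S)-8-hydroxy-4,8-dimethyldeca-4,9-dienoic acid
Conditions: 4 (2.2 equiv), LiN(iPr)2 (4.4 equiv), THF–DMPU, 0 → 40 °C; then 3, −10 °C → rt; 1 M HCl to pH 3, 0 °C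
Reagents that add atoms: none
Why: Alkylation of the carboxylic acid dianion (enolate SN2) at the primary allylic bromide gives the free γ,δ-unsaturated acid directly with the E geometry retained, one extra equivalent of dianion being spent on the tertiary hydroxyl.

Step 4
Reactants: 5 (4E,8S)-8-hydroxy-4,8-dimethyldeca-4,9-dienoic acid
Product: 7 (5S)-5-[(1R,4S)-1,4-dihydroxy-4-methylhex-5-en-1-yl]-5-methyloxolan-2-one, via epoxy acid 6 (not isolated)
Conditions: D-fructose-derived ketone 1,2:4,5-di-O-isopropylidene-β-D-erythro-2,3-hexodiulo-2,6-pyranose (C12H18O6, 0.3 equiv), KHSO5 (as 2KHSO5·KHSO4·K2SO4, 1.5 equiv), K2CO3, Bu4NHSO4, Na2B4O7/Na2H2EDTA buffer (pH 10.5), MeCN–CH2(OMe)2–H2O, −5 °C; then aq. KHSO4 to pH 3, EtOAc, 0 °C → rt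
Reagents that add atoms: potassium peroxymonosulfate KHSO5, [K+].[O-]S(=O)(=O)OO
Why: Shi asymmetric epoxidation with the D-fructose-derived dioxirane attacks only the electron-rich E-trisubstituted olefin and gives the (R,R)-epoxide (C5 becomes R), after which the acid-promoted 5-exo epoxide opening by the molecule's own carboxyl at the tertiary carbon inverts C4 to S, an attack expected to outrun capture of C5 by the tertiary hydroxyl because it is both 5-exo and Markovnikov.

Step 5
Reactants: 8 furan-3-carbaldehyde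
Product: 9 3-vinylfuran
Conditions: Ph3PCH3Br (1.2 equiv), KOtBu (1.2 equiv), THF, 0 °C → rt; distilled and used as a THF solution
Reagents that add atoms: methyltriphenylphosphonium bromide, C[P+](c1ccccc1)(c1ccccc1)c1ccccc1.[Br-]
Why: Wittig methylenation of an aromatic aldehyde is reliable and creates no stereo-element.

Step 6
Reactants: 10 pent-1-en-4-yne
Product: 12 (1E)-1-iodo-2-methylpenta-1,4-diene, via alkenylalane 11 (not isolated)
Conditions: Me3Al (2 equiv), Cp2ZrCl2 (0.2 equiv), CH2Cl2, 0 °C → rt; then I2, THF, −30 → 0 °C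
Reagents that add atoms: trimethylaluminium, C[Al](C)C; iodine, [I][I]
Why: Negishi zirconium-catalysed methylalumination adds methyl and aluminium syn across the alkyne (methyl to the internal carbon) and iodinolysis retains the geometry, so the E trisubstituted olefin of the target is fixed while the isolated terminal alkene is not carbometalated.

Step 7
Reactants: 9 3-vinylfuran; 12 (1E)-1-iodo-2-methylpenta-1,4-diene
Product: 14 3-[(3E)-4-methylhepta-3,6-dien-1-yl]furan, via alkylborane 13 (not isolated)
Conditions: 9 (1.2 equiv), 9-BBN (1.1 equiv), THF, 0 °C → rt; then 12 (1.0 equiv), PdCl2(dppf) (5 mol%), AsPh3 (5 mol%), 3 M aq. NaOH, THF–DMF, rt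
Reagents that add atoms: none
Why: Anti-Markovnikov hydroboration of the vinylarene followed by B-alkyl Suzuki–Miyaura coupling joins sp3 to sp2 carbon with retention of the alkenyl geometry, and the borane is consumed before the iodide with its terminal olefin is added.

Step 8
Reactants: 7 (5S)-5-[(1R,4S)-1,4-dihydroxy-4-methylhex-5-en-1-yl]-5-methyloxolan-2-one; 14 3-[(3E)-4-methylhepta-3,6-dien-1-yl]furan
Product: 15 (5S)-5-[(1R,4S,5E,8E)-11-(furan-3-yl)-1,4-dihydroxy-4,8-dimethylundeca-5,8-dien-1-yl]-5-methyloxolan-2-one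
Conditions: second-generation Hoveyda–Grubbs catalyst RuCl2(H2IMes)(=CH-C6H4-2-OiPr) (7 mol%), 14 (2.5 equiv), 1,4-benzoquinone (10 mol%), CH2Cl2, 40 °C
Reagents that add atoms: none
Why: Olefin cross-metathesis between a terminal olefin and an unprotected tertiary allylic alcohol (slow to homodimerise) gives the E-disubstituted olefin for steric reasons, while the trisubstituted olefin, furan, lactone and hydroxyls are spectators, benzoquinone suppresses isomerisation of the skipped diene, and no stereocentre is touched.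

## Compound list

1 | (S)-(+)-linalool, (3S)-3,7-dimethylocta-1,6-dien-3-ol | C=C[C@@](C)(O)CCC=C(C)C | starting material
2 | (2E,6S)-2,6-dimethylocta-2,7-diene-1,6-diol | C=C[C@@](C)(O)CC/C=C(\C)CO | intermediate
3 | (3S,6E)-8-bromo-3,7-dimethylocta-1,6-dien-3-ol | C=C[C@@](C)(O)CC/C=C(\C)CBr | intermediate
4 | acetic acid | CC(=O)O | starting material
5 | (4E,8S)-8-hydroxy-4,8-dimethyldeca-4,9-dienoic acid | C=C[C@@](C)(O)CC/C=C(\C)CCC(=O)O | intermediate
6 | 3-[(2R,3R)-3-[(3S)-3-hydroxy-3-methylpent-4-en-1-yl]-2-methyloxiran-2-yl]propanoic acid (not isolated) | C=C[C@@](C)(O)CC[C@H]1O[C@]1(C)CCC(=O)O | intermediate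
7 | (5S)-5-[(1R,4S)-1,4-dihydroxy-4-methylhex-5-en-1-yl]-5-methyloxolan-2-one | C=C[C@@](C)(O)CC[C@@H](O)[C@]1(C)CCC(=O)O1 | intermediate
8 | furan-3-carbaldehyde | O=Cc1ccoc1 | starting material
9 | 3-vinylfuran | C=Cc1ccoc1 | intermediate
10 | pent-1-en-4-yne | C=CCC#C | starting material
11 | dimethyl[(1E)-2-methylpenta-1,4-dien-1-yl]alumane (not isolated) | C=CC/C(C)=C/[Al](C)C | intermediate
12 | (1E)-1-iodo-2-methylpenta-1,4-diene | C=CC/C(C)=C/I | intermediate
13 | 9-[2-(furan-3-yl)ethyl]-9-borabicyclo[3.3.1]nonane (not isolated) | c1cc(CCB2C3CCCC2CCC3)co1 | intermediate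
14 | 3-[(3E)-4-methylhepta-3,6-dien-1-yl]furan | C=CC/C(C)=C/CCc1ccoc1 | intermediate
15 | (5S)-5-[(1R,4S,5E,8E)-11-(furan-3-yl)-1,4-dihydroxy-4,8-dimethylundeca-5,8-dien-1-yl]-5-methyloxolan-2-one (CNP0151262.1) | C/C(=C\CCc1ccoc1)C/C=C/[C@@](C)(O)CC[C@@H](O)[C@]1(C)CCC(=O)O1 | target

## Step count and risks

Total step count: 8. Longest linear sequence: 5 steps (1 → 2 → 3 → 5 → 7 → 15).

**Step 4 (most likely to fail).** The free C8 hydroxyl can open the epoxide at C5 (5-exo, as in linalool oxide formation) and give a tetrahydrofuran instead of the lactone. The facial selectivity of the epoxidation (typically 90–95%) also leaves a minor diastereomer to remove. The fallback sets out from 5 and returns at 7, masking the competing hydroxyl first. 5 is silylated (Et3SiOTf, 2,6-lutidine, CH2Cl2, −78 °C) to triethylsilyl (4E,8S)-4,8-dimethyl-8-(triethylsilyloxy)deca-4,9-dienoate F1. Its silyl ester is cleaved in the aqueous K2CO3 work-up to (4E,8S)-4,8-dimethyl-8-(triethylsilyloxy)deca-4,9-dienoic acid F2. The same ketone/KHSO5 epoxidation gives 3-[(2R,3R)-2-methyl-3-[(3S)-3-methyl-3-(triethylsilyloxy)pent-4-en-1-yl]oxiran-2-yl]propanoic acid F3, in which only the carboxyl can open the epoxide. Acidification to pH 3 then gives (5S)-5-[(1R,4S)-1-hydroxy-4-methyl-4-(triethylsilyloxy)hex-5-en-1-yl]-5-methyloxolan-2-one F4, and Bu4NF/AcOH in THF frees 7.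

**Step 8.** The hindered tertiary allylic alcohol may react sluggishly, and the furyl skipped diene 14 can homodimerise or isomerise under ruthenium. The fallback sets out from 7 and returns at 15, changing the last bond formed. The metathesis is run with the small, volatile iodide 12 (5 equiv, same ruthenium catalyst), which tolerates a large excess and carries neither the furan nor a second reactive olefin. This gives (5S)-5-[(1R,4S,5E,8E)-1,4-dihydroxy-9-iodo-4,8-dimethylnona-5,8-dien-1-yl]-5-methyloxolan-2-one F5. B-alkyl Suzuki coupling of this iodide with borane 13 (made from 9 as in step 7; PdCl2(dppf), AsPh3, K3PO4, DMF–THF–H2O, rt, then brief acidification to re-close any opened lactone) installs the furylethyl group and gives 15.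

**Step 3.** The strongly basic acetate dianion may eliminate or attack the unprotected bromo alcohol unselectively. The fallback sets out from 3 and returns at 5 by malonic ester synthesis. 3 is alkylated with the sodium salt of dimethyl malonate (NaH, THF, 0 °C → rt) to dimethyl 2-[(2E,6S)-6-hydroxy-2,6-dimethylocta-2,7-dien-1-yl]propanedioate F6. LiOH in THF–H2O gives 2-[(2E,6S)-6-hydroxy-2,6-dimethylocta-2,7-dien-1-yl]propanedioic acid F7, which loses carbon dioxide on heating in pyridine (100 °C) to give 5.

## Further compounds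

F1 | step 4 | triethylsilyl (4E,8S)-4,8-dimethyl-8-(triethylsilyloxy)deca-4,9-dienoate | C=C[C@@](C)(O[Si](CC)(CC)CC)CC/C=C(\C)CCC(=O)O[Si](CC)(CC)CC
F2 | step 4 | (4E,8S)-4,8-dimethyl-8-(triethylsilyloxy)deca-4,9-dienoic acid | C=C[C@@](C)(O[Si](CC)(CC)CC)CC/C=C(\C)CCC(=O)O
F3 | step 4 | 3-[(2R,3R)-2-methyl-3-[(3S)-3-methyl-3-(triethylsilyloxy)pent-4-en-1-yl]oxiran-2-yl]propanoic acid | C=C[C@@](C)(O[Si](CC)(CC)CC)CC[C@H]1O[C@]1(C)CCC(=O)O
F4 | step 4 | (5S)-5-[(1R,4S)-1-hydroxy-4-methyl-4-(triethylsilyloxy)hex-5-en-1-yl]-5-methyloxolan-2-one | C=C[C@@](C)(O[Si](CC)(CC)CC)CC[C@@H](O)[C@]1(C)CCC(=O)O1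
F5 | step 8 | (5S)-5-[(1R,4S,5E,8E)-1,4-dihydroxy-9-iodo-4,8-dimethylnona-5,8-dien-1-yl]-5-methyloxolan-2-one | I/C=C(\C)C/C=C/[C@@](C)(O)CC[C@@H](O)[C@]1(C)CCC(=O)O1
F6 | step 3 | dimethyl 2-[(2E,6S)-6-hydroxy-2,6-dimethylocta-2,7-dien-1-yl]propanedioate | C=C[C@@](C)(O)CC/C=C(\C)CC(C(=O)OC)C(=O)OC
F7 | step 3 | 2-[(2E,6S)-6-hydroxy-2,6-dimethylocta-2,7-dien-1-yl]propanedioic acid | C=C[C@@](C)(O)CC/C=C(\C)CC(C(=O)O)C(=O)O
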